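The route rests on cutting the bridging 3(2H)-furanone (O3, C3, C2, C1, C10; germacrane numbering) at C2–C1 and O3–C10, which leaves an enolate unit (C2=C3–O3) and a glycidic acyl unit (C1, C10). Both bonds are made in one operation by ring contraction of an eleven-membered thiolactone, C1(=O)–S–C2H2–C3(=O), that carries a trans C9–C10 epoxide. Phosphine-driven sulfur extrusion joins C2 to C1 and closes the ten-membered carbocycle. The 1,3-diketonate oxygen O3 then opens the epoxide at C10 with inversion, closing the furanone and freeing O9. The step exploits the 1,3-dioxygenated C1–C2–C3 array of the furanone ring and the anti O3/O9 relationship across C10–C9.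

Key step: step 17

Numbering: C1 ring ketone, C2 =CH, C3 enol-ether carbon, O3 ring oxygen, C4=C5 olefin (C15 methyl), C6 lactone carbinol, C7, C8 isovalerate carbinol, C9 acetate carbinol, C10 quaternary carbon (C14 methyl), C11–C13 methylene lactone.
Assumption: (9H-fluoren-9-yl)methanethiol 14, stannane 21 and the ligand (−)-MIB, (2S)-3-exo-morpholinoisoborneol, are taken as commercially available.

Step 1
Reactants: 1 but-2-yn-1-ol
Product: 2 (Z)-3-iodobut-2-en-1-ol
Conditions: NaAlH2(OCH2CH2OMe)2, THF, 0 °C to rt; then I2, −78 °C to 0 °C; H2O work-up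
Reagents that add atoms: iodine, II
Why: Hydroxyl-directed trans-hydroalumination places aluminium on C4 in a cyclic alanate and iodinolysis with retention should give the Z-vinyl iodide, which fixes the Z-C4=C5 geometry of the target (hydroalumination–iodination).

Step 2
Reactants: 2 (Z)-3-iodobut-2-en-1-ol
Product: 3 (Z)-3-iodobut-2-enal
Conditions: MnO2, CH2Cl2, rt, dark
Reagents that add atoms: none
Why: Neutral allylic alcohol oxidation on MnO2 leaves the vinyl iodide untouched and should keep the Z-olefin if the aldehyde is used at once.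

Step 3
Reactants: 3 (Z)-3-iodobut-2-enal
Product: 4 (3S,4Z)-5-iodohexa-1,4-dien-3-ol
Conditions: Zn(CH=CH2)2 [from CH2=CHMgBr, ZnCl2, Et2O, salts removed with 1,4-dioxane], (−)-MIB (10 mol %), toluene, −20 °C; H2O work-up
Reagents that add atoms: divinylzinc, C=C[Zn]C=C (made in the flask from vinylmagnesium bromide, C=C[Mg]Br, and ZnCl2)
Why: In this amino-alcohol-catalysed asymmetric vinylzinc addition, the (−)-MIB–zinc complex should deliver the vinyl group to the Si face of the aldehyde, as it does for dialkylzincs, and so set C6 as the S carbinol.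

Step 4
Reactants: 4 (3S,4Z)-5-iodohexa-1,4-dien-3-ol; 5 2-(bromomethyl)prop-2-enoic acid
Product: 6 (3S,4Z)-5-iodohexa-1,4-dien-3-yl 2-(bromomethyl)prop-2-enoate
Conditions: DCC, DMAP (5 mol %), CH2Cl2, −20 °C to 0 °C
Reagents that add atoms: none
Why: Steglich esterification acylates the carbinol oxygen with retention at C6, and the low temperature and low DMAP loading should limit attack on the allylic bromide.

Step 5
Reactants: 6 (3S,4Z)-5-iodohexa-1,4-dien-3-yl 2-(bromomethyl)prop-2-enoate
Product: 7 (5S)-3-(bromomethyl)-5-[(1Z)-2-iodoprop-1-en-1-yl]furan-2(5H)-one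
Conditions: second-generation Hoveyda–Grubbs catalyst (5 mol %), toluene (5 mM), 80 °C
Reagents that add atoms: none
Why: In this ring-closing metathesis the ruthenium carbene should load on the monosubstituted vinyl group and close onto the 1,1-disubstituted acrylate to the butenolide with loss of ethene, while the trisubstituted iodoalkene stays inert.

Step 6
Reactants: 8 (tert-butyldimethylsilyloxy)acetaldehyde; 9 ethyl 2-(triphenylphosphoranylidene)propanoate
Product: 10 ethyl (2E)-4-(tert-butyldimethylsilyloxy)-2-methylbut-2-enoate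
Conditions: CH2Cl2, rt
Reagents that add atoms: none
Why: Wittig olefination with the stabilised α-branched ylide should give the E-trisubstituted enoate, in which C8 is trans to C1.

Step 7
Reactants: 10 ethyl (2E)-4-(tert-butyldimethylsilyloxy)-2-methylbut-2-enoate
Product: 11 (2E)-4-(tert-butyldimethylsilyloxy)-2-methylbut-2-en-1-ol
Conditions: i-Bu2AlH (2.2 equiv), CH2Cl2, −78 °C; H2O work-up
Reagents that add atoms: none
Why: 1,2-Reduction of the enoate with i-Bu2AlH should give the allylic alcohol without change of olefin geometry or loss of the silyl ether.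

Step 8
Reactants: 11 (2E)-4-(tert-butyldimethylsilyloxy)-2-methylbut-2-en-1-ol
Product: 12 [(2R,3R)-3-(tert-butyldimethylsilyloxymethyl)-2-methyloxiran-2-yl]methanol
Conditions: Ti(Oi-Pr)4 (10 mol %), D-(−)-diethyl tartrate (12 mol %), t-BuOOH, 4 Å molecular sieves, CH2Cl2, −20 °C
Reagents that add atoms: tert-butyl hydroperoxide, CC(C)(C)OO
Why: In the Sharpless asymmetric epoxidation the D-(−)-tartrate complex should deliver oxygen to the top face of the E-allylic alcohol (CH2OH drawn lower right), setting C9 and C10 by reagent control, and the syn addition keeps C8 trans to C1.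

Step 9
Reactants: 12 [(2R,3R)-3-(tert-butyldimethylsilyloxymethyl)-2-methyloxiran-2-yl]methanol
Product: 13 (2S,3R)-3-(tert-butyldimethylsilyloxymethyl)-2-methyloxirane-2-carboxylic acid
Conditions: RuCl3 (2 mol %), NaIO4, MeCN/EtOAc/H2O, 0 °C to rt
Reagents that add atoms: water, O (enters through the aldehyde hydrate; NaIO4, [Na+].[O-]I(=O)(=O)=O, is the terminal oxygen source)
Why: Catalytic RuO4 oxidation is the standard conversion of 2,3-epoxy alcohols into glycidic acids and should spare the epoxide and silyl ether, the descriptor at C10 changing only through the priority switch.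

Step 10
Reactants: 13 (2S,3R)-3-(tert-butyldimethylsilyloxymethyl)-2-methyloxirane-2-carboxylic acid; 14 (9H-fluoren-9-yl)methanethiol
Product: 15 S-(9H-fluoren-9-ylmethyl) (2S,3R)-3-(tert-butyldimethylsilyloxymethyl)-2-methyloxirane-2-carbothioate
Conditions: DCC, DMAP (5 mol %), CH2Cl2, 0 °C
Reagents that add atoms: none
Why: Steglich-type thioesterification should install sulfur on C1 as a base-releasable thioacid equivalent, and C10 bears no hydrogen and so cannot epimerise.

Step 11
Reactants: 15 S-(9H-fluoren-9-ylmethyl) (2S,3R)-3-(tert-butyldimethylsilyloxymethyl)-2-methyloxirane-2-carbothioate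
Product: 16 S-(9H-fluoren-9-ylmethyl) (2S,3R)-3-(hydroxymethyl)-2-methyloxirane-2-carbothioate
Conditions: HF·pyridine, pyridine, THF, 0 °C
Reagents that add atoms: none
Why: Buffered fluoride desilylation is not basic enough to cleave the fluorenylmethyl thioester, and the trans-epoxide keeps the freed C8 hydroxyl from lactonising onto C1.

Step 12
Reactants: 16 S-(9H-fluoren-9-ylmethyl) (2S,3R)-3-(hydroxymethyl)-2-methyloxirane-2-carbothioate
Product: 17 S-(9H-fluoren-9-ylmethyl) (2S,3S)-3-formyl-2-methyloxirane-2-carbothioate
Conditions: Dess–Martin periodinane, CH2Cl2, 0 °C to rt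
Reagents that add atoms: none
Why: Dess–Martin oxidation should give the configurationally stable α,β-epoxy aldehyde under non-basic conditions, the C9 descriptor changing only by priority.

Step 13
Reactants: 7 (5S)-3-(bromomethyl)-5-[(1Z)-2-iodoprop-1-en-1-yl]furan-2(5H)-one; 17 S-(9H-fluoren-9-ylmethyl) (2S,3S)-3-formyl-2-methyloxirane-2-carbothioate
Product: 18 seco alcohol (4Z,6S,7R,8R,9R,10S): α-methylene-γ-butyrolactone with the (Z)-2-iodopropenyl group on C6 and, trans to it on C7, the C8 carbinol that bears the epoxy thioester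
Conditions: Zn dust, THF/sat. aq. NH4Cl, 0 °C to rt
Reagents that add atoms: none
Why: In this Barbier 2-(alkoxycarbonyl)allylation the allylzinc should react at C7 through a Zimmerman–Traxler chair on the butenolide face anti to the C6 side chain (C7 trans to C6), its ring-locked E-type geometry giving the anti C7/C8 carbinol (8R), which is also the Felkin–Anh sense of the epoxy aldehyde.

Step 14
Reactants: 18 seco alcohol (4Z,6S,7R,8R,9R,10S); 19 3-methylbutanoic acid (isovaleric acid)
Product: 20 seco isovalerate (4Z,6S,7S,8S,9R,10S)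
Conditions: PPh3, DIAD, toluene, 0 °C to rt
Reagents that add atoms: none
Why: In the Mitsunobu esterification, SN2 displacement of the C8 oxyphosphonium ion by isovalerate should invert C8 to the required configuration and install the ester in the same step, an epoxy carbinol being unable to ionise.

Step 15
Reactants: 20 seco isovalerate (4Z,6S,7S,8S,9R,10S); 21 tributyl(1-ethoxyvinyl)stannane
Product: 23 bromomethyl ketone (4Z,6R,7S,8S,9R,10S), via ethoxydiene 22 (not isolated)
Conditions: Pd2(dba)3 (5 mol %), AsPh3 (20 mol %), DMF, 40 °C; then NBS, THF/H2O, 0 °C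
Reagents that add atoms: N-bromosuccinimide, O=C1CCC(=O)N1Br; water, O
Why: Copper-free Stille coupling should replace iodine with retention of the Z geometry and leave the thioester alone, and the 2-ethoxydiene, by far the most electron-rich olefin, should be brominated at its terminal CH2 (C2) and hydrolysed to the bromomethyl ketone.

Step 16
Reactants: 23 bromomethyl ketone (4Z,6R,7S,8S,9R,10S)
Product: 25 eleven-membered thiolactone (4Z,6R,7S,8S,9R,10S), via thioacid 24 (not isolated)
Conditions: DBU (1.2 equiv), MeCN (1 mM, slow addition of 23), 0 °C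
Reagents that add atoms: none
Why: E1cB cleavage of the fluorenylmethyl thioester frees the thiocarboxylate, a soft nucleophile that should displace the α-keto bromide irreversibly (SN2, 11-exo-tet) under high dilution, whereas its additions to the Michael acceptors are reversible.

Step 17
Reactants: 25 eleven-membered thiolactone (4Z,6R,7S,8S,9R,10S)
Product: 28 9-hydroxy furanone (4Z,6R,7S,8S,9R,10R), via thiirane alkoxide 26 (not isolated), via epoxy diketone 27 (not isolated)
Conditions: PPh3 (3 equiv), i-Pr2NEt (2 equiv), LiClO4 (5 equiv), MeCN (2 mM), 70 °C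
Reagents that add atoms: none
Why: Proposed new method: Li+/amine soft enolisation of the doubly activated C2H2 lets C2 add to the thioester carbonyl C1 (3-exo-trig) to give thiirane alkoxide 26, PPh3 takes the sulfur irreversibly as Ph3P=S to leave the ten-membered epoxy-1,3-diketonate 27 (C2–C1 bond), and its enolate oxygen O3 then opens the Li+-activated epoxide at C10 (O3–C10 bond) to give 28 after proton transfer to O9. The closest known reaction types are the Eschenmoser sulfide contraction of S-(2-oxoalkyl) thiocarboxylates to 1,3-dicarbonyl compounds, also known as a ring contraction of thia-macrolides to medium-ring β-keto lactones, and the base-induced O-cyclisation of γ-halo-1,3-diketones to 3(2H)-furanones; their coupling through an α,β-epoxy thiolactone is what is new. The ten-membered carbocycle is closed by contraction of the eleven-membered ring (3-exo-trig addition, then extrusion), so no end-to-end C–C macrocyclisation is needed, and the furanone is closed 5-exo-tet through the in-plane lone pair of the enolate oxygen. C10 is the only stereocentre that changes: backside attack inverts the epoxide carbon set in step 8 (10S to 10R), which places O3 anti to O9, while C9 keeps its C–O bond and C6–C8 are untouched. The step needs C- instead of O-acyl transfer (the sulfur relay can only hand C1 to C2), 5-exo instead of 6-endo opening (C9 is shielded by the C8 ester and its attack would give the more strained six-membered bridge) and the absence of nucleophilic halide, which would cause double inversion at C10 (25 is freed from bromide and LiClO4 has an inert anion). The Z-C4=C5 bond, the trans-lactone and the trans-epoxide already hold the ring in the shape of the natural skeleton, and release of epoxide strain together with formation of the vinylogous ester makes the last step irreversible.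

Step 18
Reactants: 28 9-hydroxy furanone (4Z,6R,7S,8S,9R,10R)
Product: 29 target CNP0255553.1 (4Z,6R,7S,8S,9R,10R)
Conditions: Ac2O, DMAP (10 mol %), pyridine, CH2Cl2, 0 °C to rt
Reagents that add atoms: acetic anhydride, CC(=O)OC(C)=O
Why: DMAP-catalysed acetylation should cap the hindered C9 alcohol on oxygen without touching any stereocentre.

Compound list
1 | but-2-yn-1-ol | CC#CCO | starting material
2 | (Z)-3-iodobut-2-en-1-ol | OC/C=C(/C)I | intermediate
3 | (Z)-3-iodobut-2-enal | O=C/C=C(/C)I | intermediate
4 | (3S,4Z)-5-iodohexa-1,4-dien-3-ol | C=C[C@H](O)/C=C(/C)I | intermediate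
5 | 2-(bromomethyl)prop-2-enoic acid | C=C(CBr)C(=O)O | starting material
6 | (3S,4Z)-5-iodohexa-1,4-dien-3-yl 2-(bromomethyl)prop-2-enoate | C=C(CBr)C(=O)O[C@@H](C=C)/C=C(/C)I | intermediate
7 | (5S)-3-(bromomethyl)-5-[(1Z)-2-iodoprop-1-en-1-yl]furan-2(5H)-one | O=C1O[C@H](/C=C(/C)I)C=C1CBr | intermediate
8 | (tert-butyldimethylsilyloxy)acetaldehyde | O=CCO[Si](C)(C)C(C)(C)C | starting material
9 | ethyl 2-(triphenylphosphoranylidene)propanoate | CCOC(=O)C(C)=P(c1ccccc1)(c1ccccc1)c1ccccc1 | starting material
10 | ethyl (2E)-4-(tert-butyldimethylsilyloxy)-2-methylbut-2-enoate | CCOC(=O)/C(C)=C/CO[Si](C)(C)C(C)(C)C | intermediate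
11 | (2E)-4-(tert-butyldimethylsilyloxy)-2-methylbut-2-en-1-ol | OC/C(C)=C/CO[Si](C)(C)C(C)(C)C | intermediate
12 | [(2R,3R)-3-(tert-butyldimethylsilyloxymethyl)-2-methyloxiran-2-yl]methanol | CC(C)(C)[Si](C)(C)OC[C@H]1O[C@]1(C)CO | intermediate
13 | (2S,3R)-3-(tert-butyldimethylsilyloxymethyl)-2-methyloxirane-2-carboxylic acid | CC(C)(C)[Si](C)(C)OC[C@H]1O[C@]1(C)C(=O)O | intermediate
14 | (9H-fluoren-9-yl)methanethiol | SCC1c2ccccc2-c2ccccc21 | starting material
15 | S-(9H-fluoren-9-ylmethyl) (2S,3R)-3-(tert-butyldimethylsilyloxymethyl)-2-methyloxirane-2-carbothioate | CC(C)(C)[Si](C)(C)OC[C@H]1O[C@]1(C)C(=O)SCC2c3ccccc3-c3ccccc32 | intermediate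
16 | S-(9H-fluoren-9-ylmethyl) (2S,3R)-3-(hydroxymethyl)-2-methyloxirane-2-carbothioate | OC[C@H]1O[C@]1(C)C(=O)SCC2c3ccccc3-c3ccccc32 | intermediate
17 | S-(9H-fluoren-9-ylmethyl) (2S,3S)-3-formyl-2-methyloxirane-2-carbothioate | O=C[C@H]1O[C@]1(C)C(=O)SCC2c3ccccc3-c3ccccc32 | intermediate
18 | seco alcohol, 8-epi series (4Z,6S,7R,8R,9R,10S) | C=C1C(=O)O[C@H](/C=C(/C)I)[C@H]1[C@@H](O)[C@H]2O[C@]2(C)C(=O)SCC3c4ccccc4-c4ccccc43 | intermediate
19 | 3-methylbutanoic acid (isovaleric acid) | CC(C)CC(=O)O | starting material
20 | seco isovalerate with vinyl iodide (4Z,6S,7S,8S,9R,10S) | C=C1C(=O)O[C@H](/C=C(/C)I)[C@H]1[C@H](OC(=O)CC(C)C)[C@H]2O[C@]2(C)C(=O)SCC3c4ccccc4-c4ccccc43 | intermediate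
21 | tributyl(1-ethoxyvinyl)stannane | CCCC[Sn](CCCC)(CCCC)C(=C)OCC | starting material
22 | ethoxydiene, not isolated (4Z,6R,7S,8S,9R,10S) | C=C1C(=O)O[C@H](/C=C(/C)C(=C)OCC)[C@H]1[C@H](OC(=O)CC(C)C)[C@H]2O[C@]2(C)C(=O)SCC3c4ccccc4-c4ccccc43 | intermediate
23 | bromomethyl ketone (4Z,6R,7S,8S,9R,10S) | C=C1C(=O)O[C@H](/C=C(/C)C(=O)CBr)[C@H]1[C@H](OC(=O)CC(C)C)[C@H]2O[C@]2(C)C(=O)SCC3c4ccccc4-c4ccccc43 | intermediate
24 | thioacid, not isolated, present as its DBU salt (4Z,6R,7S,8S,9R,10S) | C=C1C(=O)O[C@H](/C=C(/C)C(=O)CBr)[C@H]1[C@H](OC(=O)CC(C)C)[C@H]2O[C@]2(C)C(=O)S | intermediate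
25 | eleven-membered thiolactone, S between C1 and C2 (4Z,6R,7S,8S,9R,10S) | C=C1C(=O)O[C@@H]2/C=C(/C)C(=O)CSC(=O)[C@@]3(C)O[C@@H]3[C@@H](OC(=O)CC(C)C)[C@@H]12 | intermediate
26 | thiirane alkoxide, not isolated, drawn as the alcohol, C1 and C2 configuration open | C=C1C(=O)O[C@@H]2/C=C(/C)C(=O)C4SC4(O)[C@@]3(C)O[C@@H]3[C@@H](OC(=O)CC(C)C)[C@@H]12 | intermediate
27 | ten-membered epoxy 1,3-diketone, not isolated, drawn as the diketo form (4Z,6R,7S,8S,9R,10S) | C=C1C(=O)O[C@@H]2/C=C(/C)C(=O)CC(=O)[C@@]3(C)O[C@@H]3[C@@H](OC(=O)CC(C)C)[C@@H]12 | intermediate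
28 | 9-hydroxy furanone, 9-deacetyl target (4Z,6R,7S,8S,9R,10R) | C=C1C(=O)O[C@@H]2/C=C(/C)C3=CC(=O)[C@](C)(O3)[C@H](O)[C@@H](OC(=O)CC(C)C)[C@@H]12 | intermediate
29 | CNP0255553.1 (4Z,6R,7S,8S,9R,10R) | C=C1C(=O)O[C@@H]2/C=C(/C)C3=CC(=O)[C@](C)(O3)[C@H](OC(C)=O)[C@@H](OC(=O)CC(C)C)[C@@H]12 | target

Total step count: 18
Longest linear sequence: 13 steps (8 to 29, steps 6–18); the branch from 1 contributes 5 steps before the union in step 13.

Steps most likely to fail

Step 17 (labelled step). The cascade may stall at the lithium diketonate after sulfur extrusion. The epoxide may be opened at C9 in the 6-endo mode. The base may also move the isovaleryl group from O8 to the newly freed O9. The fallback sets out from 25 and comes back at 28. The two bond formations are uncoupled, and the second is changed from anionic to electrophilic activation, each stage being known chemistry. A classical Eschenmoser sulfide contraction with P(OEt)3, i-Pr2NEt and LiClO4 in MeCN at 40 °C, quenched with pH 7 buffer, should stop at epoxy diketone 27, which is isolated as its neutral enol. Catalytic Sc(OTf)3 in CH2Cl2 at −20 °C then binds the epoxide oxygen. The neutral enol oxygen O3 closes the furanone in an acid-catalysed 5-exo epoxide-opening etherification with the same inversion at C10. No alkoxide is formed, which removes the cause of acyl migration.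

Step 16. Intermolecular S-alkylation may lead to oligomers. The thiocarboxylate may be lost by conjugate addition to the methylene lactone. DBU may be alkylated by the bromoketone. The fallback sets out from 20 and comes back at 25, bypassing steps 15 and 16, and closes the eleven-membered ring at C3–C4 instead of at S–C2. DBU cleavage of the fluorenylmethyl thioester of 20 in the presence of chloroacetaldehyde should give, by intermolecular S-alkylation, the S-(2-oxoethyl) thioester F1. A Nozaki–Hiyama–Kishi macrocyclisation (CrCl2, NiCl2 1 mol %, DMF, 2 mM) joins the vinyl iodide carbon C4 to the aldehyde carbon C3 with retention of the Z geometry. It gives the macrocyclic allylic alcohol F2 as either C3 epimer. Dess–Martin oxidation of F2 gives 25.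

Step 14. Activation of the hindered C8 carbinol may be slow, the weakly acidic isovaleric acid may be outcompeted by the hydrazide, and elimination may take over. The fallback sets out from 18 and comes back at 20, and separates activation from displacement. ClCH2SO2Cl and pyridine in CH2Cl2 at 0 °C should give the chloromethanesulfonate F3. Caesium isovalerate with 18-crown-6 in toluene at 40–60 °C then displaces the sulfonate in an SN2 reaction with the same inversion at C8.

Further compounds
F0 | step 17 | none | none
F1 | step 16 | S-(2-oxoethyl) thioester of the seco isovalerate (4Z,6S,7S,8S,9R,10S) | C=C1C(=O)O[C@H](/C=C(/C)I)[C@H]1[C@H](OC(=O)CC(C)C)[C@H]2O[C@]2(C)C(=O)SCC=O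
F2 | step 16 | eleven-membered thiolactone with C3 carbinol, C3 configuration open | C=C1C(=O)O[C@@H]2/C=C(/C)C(O)CSC(=O)[C@@]3(C)O[C@@H]3[C@@H](OC(=O)CC(C)C)[C@@H]12
F3 | step 14 | C8 chloromethanesulfonate of 18 (4Z,6S,7S,8R,9R,10S) | C=C1C(=O)O[C@H](/C=C(/C)I)[C@H]1[C@@H](OS(=O)(=O)CCl)[C@H]2O[C@]2(C)C(=O)SCC3c4ccccc4-c4ccccc43
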